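**Retrosynthetic overview**

1. Ring order: the A ring is bought as 3,5-dimethoxyphenol 1. The pyranone C ring is closed first (1 + methoxyacetic acid 2 + one carbon from DMF → ketone 3 → 3,5,7-trimethoxychromone 4). The B ring is attached last.
2. Stereochemistry: Cu-catalysed enantioselective β-borylation of 4 gives the 2-boryl chromanone (5, then BF3K salt 6) with the 3-OMe trans. This is a chiral homoenolate equivalent of the chromanone.
3. Key disconnection C2–C1′: the homoenolate carbon C2 of 6 is joined to C5 of 2-methoxy-1,4-benzoquinone 7, two carbons that are both natively electrophilic. The B ring arrives as a quinone, so reduction of adduct 8 gives the 2′,5′-diol/4′-OMe pattern of target 9 without protecting groups.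

Assumption: the (R,S)-Josiphos–Cu catalyst is taken to deliver boron to the C2 face that gives the (2R) boronate; if the sense proves opposite, the mirror-image ligand is used.

**Route**

Step 1
Reactants: 1 3,5-dimethoxyphenol; 2 methoxyacetic acid
Product: 4 3,5,7-trimethoxy-4H-chromen-4-one, via aryl ketone 3 (not isolated)
Conditions: BF3·OEt2 (solvent), 85 °C; then DMF, MsCl, 50 → 80 °C; aq work-up
Reagents that add atoms: N,N-dimethylformamide, CN(C)C=O
Why: BF3 drives Friedel–Crafts acylation ortho to the phenol (3 is held as its BF2 chelate), and the α-methylene is then formylated by the DMF/MsCl Vilsmeier–Haack-type reagent and cyclodehydrated onto the phenol, which is the one-pot deoxybenzoin-to-isoflavone protocol applied to an α-methoxy ketone; no stereocentre is formed.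

Step 2
Reactants: 4 3,5,7-trimethoxy-4H-chromen-4-one
Product: 6 potassium trifluoro[(2R,3R)-3,5,7-trimethoxy-4-oxochroman-2-yl]borate, via pinacol boronate 5 (not isolated)
Conditions: CuCl (5 mol%), (R,S)-Josiphos (6 mol%), NaOt-Bu (10 mol%), B2pin2 (1.2 equiv), MeOH (2 equiv), THF, 0 °C → rt; then aq KHF2 (4 equiv), MeOH, rt; recrystallise (acetone/Et2O)
Reagents that add atoms: bis(pinacolato)diboron, CC1(C)OB(OC1(C)C)B1OC(C)(C)C(C)(C)O1; potassium hydrogen difluoride, F.[F-].[K+]
Why: Proposed new method: a chiral bisphosphine–Cu–Bpin species should add boron to the enone β-carbon C2 on one face (setting C2 as R), MeOH protonates the enolate, and C3, being α to the ketone, settles under the catalytic alkoxide into the 2,3-trans isomer (3R), after which KHF2 gives a crystalline trifluoroborate whose recrystallisation upgrades dr and ee; the closest known reaction type is Cu(I)-catalysed enantioselective conjugate borylation of cyclic and α-substituted enones with B2pin2/MeOH, followed by KHF2 conversion to β-trifluoroborato ketones.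

Step 3
Reactants: 6 potassium trifluoro[(2R,3R)-3,5,7-trimethoxy-4-oxochroman-2-yl]borate; 7 2-methoxy-1,4-benzoquinone
Product: 9 (2R,3R)-2-(2,5-dihydroxy-4-methoxyphenyl)-3,5,7-trimethoxychroman-4-one, via alkylated quinone 8 (not isolated)
Conditions: 7 (3 equiv), AgNO3 (20 mol%), K2S2O8 (2.5 equiv), CH2Cl2/H2O 1:1, rt, dark; then aq Na2S2O4, EtOAc, rt, under Ar; chromatography
Reagents that add atoms: none
Why: Proposed new method: the β-trifluoroborato ketone 6 acts as a homoenolate (d3) equivalent, since one-electron oxidation of the C–B bond by Ag(II)/sulfate radical releases a nucleophilic α-aryloxy C2 radical that adds to C5 of the quinone (β to the more electrophilic C1 carbonyl, leaving the vinylogous-ester C4 carbonyl intact), oxidation of the adduct gives quinone 8 and dithionite reduces it to the hydroquinone; C2 is planar in the radical, so its configuration is re-set by the untouched (3R)-OMe centre, the quinone entering anti to the pseudo-axial OMe to give the 2,3-trans (2R,3R) product, with any cis isomer removed by chromatography; the closest known reaction type is the Ag/persulfate borono-Minisci radical C–H alkylation of quinones with secondary alkylboron reagents.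

**Compound list**

1 | 3,5-dimethoxyphenol | COc1cc(O)cc(OC)c1 | starting material
2 | methoxyacetic acid | COCC(=O)O | starting material
3 | 1-(2-hydroxy-4,6-dimethoxyphenyl)-2-methoxyethan-1-one | COCC(=O)c1c(O)cc(OC)cc1OC | intermediate
4 | 3,5,7-trimethoxy-4H-chromen-4-one | COC1=COc2cc(OC)cc(OC)c2C1=O | intermediate
5 | (2R,3R)-3,5,7-trimethoxy-2-(4,4,5,5-tetramethyl-1,3,2-dioxaborolan-2-yl)chroman-4-one (2,3-trans) | COc1cc(OC)c2c(c1)O[C@H](B1OC(C)(C)C(C)(C)O1)[C@@H](OC)C2=O | intermediate
6 | potassium trifluoro[(2R,3R)-3,5,7-trimethoxy-4-oxochroman-2-yl]borate (2,3-trans) | COc1cc(OC)c2c(c1)O[C@H]([B-](F)(F)F)[C@@H](OC)C2=O.[K+] | intermediate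
7 | 2-methoxy-1,4-benzoquinone | COC1=CC(=O)C=CC1=O | starting material
8 | 2-methoxy-5-[(2R,3R)-3,5,7-trimethoxy-4-oxochroman-2-yl]cyclohexa-2,5-diene-1,4-dione | COc1cc(OC)c2c(c1)O[C@H](C1=CC(=O)C(OC)=CC1=O)[C@@H](OC)C2=O | intermediate
9 | (2R,3R)-2-(2,5-dihydroxy-4-methoxyphenyl)-3,5,7-trimethoxychroman-4-one (2,3-trans) | COc1cc(OC)c2c(c1)O[C@H](c1cc(O)c(OC)cc1O)[C@@H](OC)C2=O | target

**Totals**

Total step count: 3. Longest linear sequence: 3 (1 → 4 → 6 → 9).

**Steps most likely to fail, with fallbacks**

Step 3 (most risky). The C2 radical may be over-oxidised back to chromone 4, may attack the quinone at oxygen or at C6, or may give a poor trans/cis ratio. Quinone 8 may also tautomerise to the flavone before it is reduced. The ee of 9 equals the C3 purity of 6 only if the cis isomer is separated and not epimerised. The fallback sets out from 6 and comes back at 9. Commercial 2-methoxyhydroquinone is benzylated (BnBr, K2CO3, DMF) to 1,4-bis(benzyloxy)-2-methoxybenzene F1 and brominated para to the methoxy group (NBS, MeCN) to 1,4-bis(benzyloxy)-2-bromo-5-methoxybenzene F2. Trifluoroborate 6 is then cross-coupled with F2 by Ir/Ni dual photoredox catalysis (Ir photocatalyst, NiCl2·dme/dtbbpy, K2HPO4, dioxane, blue LED). The same C2 radical is captured at nickel and reductively eliminated trans to the 3-OMe, giving (2R,3R)-2-[2,5-bis(benzyloxy)-4-methoxyphenyl]-3,5,7-trimethoxychroman-4-one F3. Hydrogenolysis (H2, Pd/C, EtOAc) then gives 9. This keeps the homoenolate logic but replaces the quinone by an aryl halide, at the cost of three operations.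

Step 2. The chromone is an electron-rich vinylogous ester and may react slowly or with low ee. The enolate may ring-open by retro-oxa-Michael reaction and racemise C2. Boron and the 3-OMe may undergo β-elimination. The trans/cis ratio at C3 may be modest. The fallback sets out from 4 and comes back at 5. The borylation is run with an achiral catalyst (CuCl/Xantphos, NaOt-Bu, B2pin2, MeOH, THF) to give the racemic trans boronate, that is 5 together with its enantiomer (2S,3S)-3,5,7-trimethoxy-2-(4,4,5,5-tetramethyl-1,3,2-dioxaborolan-2-yl)chroman-4-one F4. The two are separated by preparative chiral SFC, and 5 is taken on with KHF2 to 6 as in step 2. This replaces asymmetric catalysis by resolution.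

Step 1. Acylation may go partly para to the hydroxyl, and the Vilsmeier-type formylation of an α-methoxy ketone is less proven than that of deoxybenzoins. The fallback sets out from 1 and comes back at 4. The phenol is O-acylated with methoxyacetyl chloride (Et3N, CH2Cl2) to 3,5-dimethoxyphenyl methoxyacetate F5. A Fries rearrangement (TiCl4, ClCH2CH2Cl, 80 °C) gives the chelated ortho-hydroxy ketone 3, now isolated and purified. Condensation with DMF dimethyl acetal (toluene, 100 °C) gives the enaminone (Z)-3-(dimethylamino)-1-(2-hydroxy-4,6-dimethoxyphenyl)-2-methoxyprop-2-en-1-one F6. AcOH then closes the ring with loss of dimethylamine to give 4.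

**Further compounds**

F1 | step 3 | 1,4-bis(benzyloxy)-2-methoxybenzene | COc1cc(OCc2ccccc2)ccc1OCc1ccccc1
F2 | step 3 | 1,4-bis(benzyloxy)-2-bromo-5-methoxybenzene | COc1cc(OCc2ccccc2)c(Br)cc1OCc1ccccc1
F3 | step 3 | (2R,3R)-2-[2,5-bis(benzyloxy)-4-methoxyphenyl]-3,5,7-trimethoxychroman-4-one | COc1cc(OC)c2c(c1)O[C@H](c1cc(OCc3ccccc3)c(OC)cc1OCc1ccccc1)[C@@H](OC)C2=O
F4 | step 2 | (2S,3S)-3,5,7-trimethoxy-2-(4,4,5,5-tetramethyl-1,3,2-dioxaborolan-2-yl)chroman-4-one | COc1cc(OC)c2c(c1)O[C@@H](B1OC(C)(C)C(C)(C)O1)[C@H](OC)C2=O
F5 | step 1 | 3,5-dimethoxyphenyl methoxyacetate | COCC(=O)Oc1cc(OC)cc(OC)c1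
F6 | step 1 | (Z)-3-(dimethylamino)-1-(2-hydroxy-4,6-dimethoxyphenyl)-2-methoxyprop-2-en-1-one | COc1cc(O)c(C(=O)/C(OC)=C/N(C)C)c(OC)c1
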